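The oxane is cut into two three-atom pieces: O1–C2–C3 (ring oxygen, aryl-bearing benzylic carbon, adjacent CH2) and C4–C5–C6 (carbinol carbon, CH2, arylethyl-bearing carbon). In one operation a configurationally defined β-oxido alkyllithium, made by reductive lithiation of an (R)-chlorohydrin, is acylated by an alkynoic Weinreb amide (C3–C4), and the liberated alkoxide closes 6-endo-dig onto the ynone (O1–C6) to give a 2-aryl-2,3-dihydro-4H-pyran-4-one. The step exploits the latent β-alkoxy ketone relationship between O1 and C4 in the oxane ring. Face-selective hydrogenation, reduction to the axial alcohol and desilylation finish the route.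

Key step: step 6

Remark: oxane numbering is used throughout (O1, aryl-bearing C2, C3, carbinol C4, C5, arylethyl-bearing C6); TBS = tert-butyldimethylsilyl and TBSO = its ether; 1 and 6 are taken as commercial; the facial sense of the oxazaborolidine reduction in step 3 is assigned by analogy with phenacyl chloride.

Step 1
Reactants: 1 methyl 3,4-dihydroxy-5-methoxybenzoate
Product: 2 methyl 3,4-bis(TBSO)-5-methoxybenzoate
Conditions: TBSCl (2.5 equiv), imidazole, DMF, rt
Reagents that add atoms: tert-butyldimethylsilyl chloride CC(C)(C)[Si](C)(C)Cl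
Why: Imidazole-mediated O-silylation protects both catechol hydroxyls as aryl silyl ethers, which should survive the organolithium and arene radical-anion reagents used later and leave under near-neutral fluoride at the end.

Step 2
Reactants: 2 methyl 3,4-bis(TBSO)-5-methoxybenzoate
Product: 4 1-[3,4-bis(TBSO)-5-methoxyphenyl]-2-chloroethan-1-one, via lithium hemiketal adduct 3 (not isolated)
Conditions: ICH2Cl, MeLi·LiBr (slow addition), THF, −78 °C; then AcOH, −78 °C to rt
Reagents that add atoms: chloroiodomethane ClCI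
Why: Halomethyllithium homologation of an ester: chloromethyllithium, formed in the flask by iodine–lithium exchange, should add once because adduct 3 persists at −78 °C and releases ketone 4 only on acidic quench.

Step 3
Reactants: 4 1-[3,4-bis(TBSO)-5-methoxyphenyl]-2-chloroethan-1-one
Product: 5 (1R)-1-[3,4-bis(TBSO)-5-methoxyphenyl]-2-chloroethan-1-ol
Conditions: (R)-2-methyl-CBS-oxazaborolidine (10 mol%), BH3·SMe2, THF, 0 °C; then MeOH
Reagents that add atoms: none
Why: Corey–Bakshi–Shibata reduction: with aryl as the large and CH2Cl as the small group, the (R)-oxazaborolidine should deliver hydride to the carbonyl face that gives the (R)-chlorohydrin, the sense established for phenacyl chloride.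

Step 4
Reactants: 6 zingerone, 4-(4-hydroxy-3-methoxyphenyl)butan-2-one
Product: 7 4-[4-(TBSO)-3-methoxyphenyl]butan-2-one
Conditions: TBSCl, imidazole, DMF, rt
Reagents that add atoms: tert-butyldimethylsilyl chloride CC(C)(C)[Si](C)(C)Cl
Why: Imidazole-mediated silylation masks the phenol, which would otherwise quench the amide base of step 5.

Step 5
Reactants: 7 4-[4-(TBSO)-3-methoxyphenyl]butan-2-one
Product: 10 5-[4-(TBSO)-3-methoxyphenyl]-N-methoxy-N-methylpent-2-ynamide, via enol phosphate 8 (not isolated), via lithium acetylide 9 (not isolated)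
Conditions: LiN(iPr)2 (1.1 equiv), THF, −78 °C; ClP(O)(OEt)2, −78 °C to rt; LiN(iPr)2 (2.3 equiv), −78 °C to rt; ClC(O)N(OMe)Me, −78 to 0 °C
Reagents that add atoms: N-methoxy-N-methylcarbamoyl chloride CON(C)C(Cl)=O
Why: Negishi conversion of a methyl ketone into a terminal alkyne (kinetic enol phosphate formation at the methyl group, then base-induced elimination) leaves lithium acetylide 9, which is acylated in the same flask by the carbamoyl chloride (Weinreb amide synthesis).

Step 6
Reactants: 5 (1R)-1-[3,4-bis(TBSO)-5-methoxyphenyl]-2-chloroethan-1-ol; 10 5-[4-(TBSO)-3-methoxyphenyl]-N-methoxy-N-methylpent-2-ynamide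
Product: 14 (2S)-2-[3,4-bis(TBSO)-5-methoxyphenyl]-6-{2-[4-(TBSO)-3-methoxyphenyl]ethyl}-2,3-dihydro-4H-pyran-4-one, via β-oxido alkyllithium 11 (not isolated), via tetrahedral adduct 12 (not isolated), via hydroxy ynone 13 (not isolated)
Conditions: 5, n-BuLi (1.0 equiv), THF, −78 °C; LiC10H8 (lithium naphthalenide, 2.05 equiv), −78 °C; 10 (1.1 equiv), −78 °C; then t-BuOH (3 equiv), −78 to 0 °C; aq. NH4Cl
Reagents that add atoms: none
Why: Deprotonation of 5 and two-electron reduction of its C–Cl bond by lithium naphthalenide give the β-oxido alkyllithium 11 (reductive lithiation of a chlorohydrin alkoxide), whose carbanion adds to the carbonyl group of Weinreb ynamide 10 and forms the C3–C4 bond as the chelated adduct 12. Protonation by t-BuOH collapses 12 to hydroxy ynone 13, and the lithium alkoxide on C2 then adds to the alkyne carbon that carries the arylethyl chain, which forms the O1–C6 bond. The closest known reaction types are the acylation of organolithiums by Weinreb amides and the base- or metal-promoted cyclisation of β-hydroxy ynones to 2,3-dihydro-4H-pyran-4-ones. The ring closes in the 6-endo-dig mode, enforced by the polarisation of the ynone (attack at its β-carbon), whereas the 5-exo alternative would be an anti-Michael addition. No new stereocentre is created, and the C2 configuration is carried over unchanged from 5 because neither the C2–O nor the C2–H bond is touched. The step needs carbonyl addition rather than conjugate addition, which the hard primary alkyllithium and the Weinreb amide favour, and it needs 11 to resist β-elimination, which the low temperature and the poor leaving-group ability of oxide secure.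

Step 7
Reactants: 14 (2S)-2-[3,4-bis(TBSO)-5-methoxyphenyl]-6-{2-[4-(TBSO)-3-methoxyphenyl]ethyl}-2,3-dihydro-4H-pyran-4-one
Product: 15 (2S,6S)-2-[3,4-bis(TBSO)-5-methoxyphenyl]-6-{2-[4-(TBSO)-3-methoxyphenyl]ethyl}oxan-4-one
Conditions: H2 (1 atm), Pd/C (10 wt%), EtOAc, rt, stopped after one equivalent of H2
Reagents that add atoms: none
Why: Heterogeneous catalytic hydrogenation of the endocyclic vinylogous-ester alkene: hydrogen should add from the ring face opposite the C2 aryl group, which sets C6 cis to C2 (both substituents equatorial, 6S).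

Step 8
Reactants: 15 (2S,6S)-2-[3,4-bis(TBSO)-5-methoxyphenyl]-6-{2-[4-(TBSO)-3-methoxyphenyl]ethyl}oxan-4-one
Product: 16 (2S,4S,6S)-2-[3,4-bis(TBSO)-5-methoxyphenyl]-6-{2-[4-(TBSO)-3-methoxyphenyl]ethyl}oxan-4-ol
Conditions: Li[HB(s-Bu)3] (L-Selectride), THF, −78 °C; then aq. NH4Cl
Reagents that add atoms: none
Why: Ketone reduction with a bulky trialkylborohydride: attack from the equatorial direction on the chair with both substituents equatorial should give the axial C4 alcohol, trans to the C2 and C6 substituents (4S).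

Step 9
Reactants: 16 (2S,4S,6S)-2-[3,4-bis(TBSO)-5-methoxyphenyl]-6-{2-[4-(TBSO)-3-methoxyphenyl]ethyl}oxan-4-ol
Product: 17 (2S,4S,6S)-2-(3,4-dihydroxy-5-methoxyphenyl)-6-[2-(4-hydroxy-3-methoxyphenyl)ethyl]oxan-4-ol
Conditions: KHF2, MeOH, rt to 40 °C, under argon
Reagents that add atoms: none
Why: Fluoride-mediated desilylation: bifluoride in methanol cleaves aryl silyl ethers under near-neutral conditions, which spares the secondary alcohol and the benzylic C2–O1 bond and leaves all three stereocentres untouched.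

Compound list
1 | methyl 3,4-dihydroxy-5-methoxybenzoate | COC(=O)c1cc(O)c(O)c(OC)c1 | starting material
2 | methyl 3,4-bis(TBSO)-5-methoxybenzoate | COC(=O)c1cc(O[Si](C)(C)C(C)(C)C)c(O[Si](C)(C)C(C)(C)C)c(OC)c1 | intermediate
3 | lithium 1-[3,4-bis(TBSO)-5-methoxyphenyl]-2-chloro-1-methoxyethan-1-olate (hemiketal adduct, formed in the flask) | COC(O[Li])(CCl)c1cc(O[Si](C)(C)C(C)(C)C)c(O[Si](C)(C)C(C)(C)C)c(OC)c1 | intermediate
4 | 1-[3,4-bis(TBSO)-5-methoxyphenyl]-2-chloroethan-1-one | ClCC(=O)c1cc(O[Si](C)(C)C(C)(C)C)c(O[Si](C)(C)C(C)(C)C)c(OC)c1 | intermediate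
5 | (1R)-1-[3,4-bis(TBSO)-5-methoxyphenyl]-2-chloroethan-1-ol | ClC[C@H](O)c1cc(O[Si](C)(C)C(C)(C)C)c(O[Si](C)(C)C(C)(C)C)c(OC)c1 | intermediate
6 | zingerone, 4-(4-hydroxy-3-methoxyphenyl)butan-2-one | CC(=O)CCc1ccc(O)c(OC)c1 | starting material
7 | 4-[4-(TBSO)-3-methoxyphenyl]butan-2-one | CC(=O)CCc1ccc(O[Si](C)(C)C(C)(C)C)c(OC)c1 | intermediate
8 | 4-[4-(TBSO)-3-methoxyphenyl]but-1-en-2-yl diethyl phosphate (formed in the flask) | C=C(CCc1ccc(O[Si](C)(C)C(C)(C)C)c(OC)c1)OP(=O)(OCC)OCC | intermediate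
9 | {4-[4-(TBSO)-3-methoxyphenyl]but-1-yn-1-yl}lithium (formed in the flask) | [Li]C#CCCc1ccc(O[Si](C)(C)C(C)(C)C)c(OC)c1 | intermediate
10 | 5-[4-(TBSO)-3-methoxyphenyl]-N-methoxy-N-methylpent-2-ynamide | CON(C)C(=O)C#CCCc1ccc(O[Si](C)(C)C(C)(C)C)c(OC)c1 | intermediate
11 | lithium (1S)-1-[3,4-bis(TBSO)-5-methoxyphenyl]-2-lithioethan-1-olate (C,O-dilithio derivative of 5, same spatial arrangement at the carbinol carbon; formed in the flask) | [Li]C[C@H](O[Li])c1cc(O[Si](C)(C)C(C)(C)C)c(O[Si](C)(C)C(C)(C)C)c(OC)c1 | intermediate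
12 | dilithium (1S)-1-[3,4-bis(TBSO)-5-methoxyphenyl]-3-[methoxy(methyl)amino]-7-[4-(TBSO)-3-methoxyphenyl]hept-4-yne-1,3-bis(olate) (tetrahedral adduct, C3 undefined; formed in the flask) | CON(C)C(O[Li])(C[C@H](O[Li])c1cc(O[Si](C)(C)C(C)(C)C)c(O[Si](C)(C)C(C)(C)C)c(OC)c1)C#CCCc1ccc(O[Si](C)(C)C(C)(C)C)c(OC)c1 | intermediate
13 | (1S)-1-[3,4-bis(TBSO)-5-methoxyphenyl]-1-hydroxy-7-[4-(TBSO)-3-methoxyphenyl]hept-4-yn-3-one (formed in the flask) | COc1cc(CCC#CC(=O)C[C@H](O)c2cc(O[Si](C)(C)C(C)(C)C)c(O[Si](C)(C)C(C)(C)C)c(OC)c2)ccc1O[Si](C)(C)C(C)(C)C | intermediate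
14 | (2S)-2-[3,4-bis(TBSO)-5-methoxyphenyl]-6-{2-[4-(TBSO)-3-methoxyphenyl]ethyl}-2,3-dihydro-4H-pyran-4-one | COc1cc(CCC2=CC(=O)C[C@@H](c3cc(O[Si](C)(C)C(C)(C)C)c(O[Si](C)(C)C(C)(C)C)c(OC)c3)O2)ccc1O[Si](C)(C)C(C)(C)C | intermediate
15 | (2S,6S)-2-[3,4-bis(TBSO)-5-methoxyphenyl]-6-{2-[4-(TBSO)-3-methoxyphenyl]ethyl}oxan-4-one | COc1cc(CC[C@H]2CC(=O)C[C@@H](c3cc(O[Si](C)(C)C(C)(C)C)c(O[Si](C)(C)C(C)(C)C)c(OC)c3)O2)ccc1O[Si](C)(C)C(C)(C)C | intermediate
16 | (2S,4S,6S)-2-[3,4-bis(TBSO)-5-methoxyphenyl]-6-{2-[4-(TBSO)-3-methoxyphenyl]ethyl}oxan-4-ol | COc1cc(CC[C@H]2C[C@H](O)C[C@@H](c3cc(O[Si](C)(C)C(C)(C)C)c(O[Si](C)(C)C(C)(C)C)c(OC)c3)O2)ccc1O[Si](C)(C)C(C)(C)C | intermediate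
17 | (2S,4S,6S)-2-(3,4-dihydroxy-5-methoxyphenyl)-6-[2-(4-hydroxy-3-methoxyphenyl)ethyl]oxan-4-ol | COc1cc(CC[C@H]2C[C@H](O)C[C@@H](c3cc(O)c(O)c(OC)c3)O2)ccc1O | target

Total step count: 9. Longest linear sequence: 7 steps (steps 1, 2, 3, 6, 7, 8, 9).

Steps most likely to fail

Step 6. The β-oxido alkyllithium may be lost by β-elimination to the styrene or by incomplete reductive lithiation, the carbanion may add in conjugate fashion to the ynamide, and the alkoxide-mediated ring closure may be accompanied by base-induced ring opening that erodes the C2 configuration. The fallback sets out from ester 2 and lithium acetylide 9 and rejoins the route at hydroxy ynone 13. Ester 2 would be condensed with the lithium enolate of N-methoxy-N-methylacetamide (LiN(iPr)2, THF, −78 °C) to give the β-keto Weinreb amide F1. Asymmetric hydrogenation (H2, RuCl2[(R)-BINAP], EtOH, using the ligand enantiomer that gives (S)-carbinols from aroylacetyl substrates) would convert it into the (S)-β-hydroxy Weinreb amide F2. Addition of acetylide 9 (2.2 equiv, generated as in step 5 without the carbamoyl chloride) would give 13, which AgOTf (silver triflate, catalytic) in CH2Cl2 would close to 14 under non-basic conditions.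

Step 7. Hydrogenolysis of the benzylic, vinylogous-ester C2–O1 bond, over-reduction of the ketone, or insufficient facial discrimination on the catalyst surface may occur. The fallback sets out from 14 and returns at 15. Conjugate hydride delivery with Li[HB(s-Bu)3] (1.05 equiv, THF, −78 °C), by axial attack at C6 anti to the aryl group, would give the lithium enolate F3, and protonation with aq. NH4Cl would give the 2,6-cis ketone 15.

Step 8. Hydride delivery from the axial direction may compete and give the equatorial alcohol. The fallback sets out from 15 and returns at 17. NaBH4 (MeOH, −20 °C) would give the equatorial (4R)-alcohol F4 deliberately. Mitsunobu inversion (4-nitrobenzoic acid, PPh3, diisopropyl azodicarboxylate, THF) would give the (4S)-4-nitrobenzoate F5. K2CO3 in degassed MeOH would then cleave the ester and the three aryl silyl ethers together to give 17.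

Further compounds
F1 | step 6 | 3-[3,4-bis(TBSO)-5-methoxyphenyl]-N-methoxy-N-methyl-3-oxopropanamide | CON(C)C(=O)CC(=O)c1cc(O[Si](C)(C)C(C)(C)C)c(O[Si](C)(C)C(C)(C)C)c(OC)c1
F2 | step 6 | (3S)-3-[3,4-bis(TBSO)-5-methoxyphenyl]-3-hydroxy-N-methoxy-N-methylpropanamide | CON(C)C(=O)C[C@H](O)c1cc(O[Si](C)(C)C(C)(C)C)c(O[Si](C)(C)C(C)(C)C)c(OC)c1
F3 | step 7 | lithium (2S,6S)-2-[3,4-bis(TBSO)-5-methoxyphenyl]-6-{2-[4-(TBSO)-3-methoxyphenyl]ethyl}-3,6-dihydro-2H-pyran-4-olate | COc1cc(CC[C@H]2C=C(O[Li])C[C@@H](c3cc(O[Si](C)(C)C(C)(C)C)c(O[Si](C)(C)C(C)(C)C)c(OC)c3)O2)ccc1O[Si](C)(C)C(C)(C)C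
F4 | step 8 | (2S,4R,6S)-2-[3,4-bis(TBSO)-5-methoxyphenyl]-6-{2-[4-(TBSO)-3-methoxyphenyl]ethyl}oxan-4-ol | COc1cc(CC[C@H]2C[C@@H](O)C[C@@H](c3cc(O[Si](C)(C)C(C)(C)C)c(O[Si](C)(C)C(C)(C)C)c(OC)c3)O2)ccc1O[Si](C)(C)C(C)(C)C
F5 | step 8 | (2S,4S,6S)-2-[3,4-bis(TBSO)-5-methoxyphenyl]-6-{2-[4-(TBSO)-3-methoxyphenyl]ethyl}oxan-4-yl 4-nitrobenzoate | COc1cc(CC[C@H]2C[C@H](OC(=O)c4ccc(cc4)[N+](=O)[O-])C[C@@H](c3cc(O[Si](C)(C)C(C)(C)C)c(O[Si](C)(C)C(C)(C)C)c(OC)c3)O2)ccc1O[Si](C)(C)C(C)(C)C
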